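The dihydrofuran ring is disconnected at O1–C2. C2 is benzylic to the 3,4,5-trimethoxyphenyl ring, so under acid its hydroxyl leaves as water and the phenol oxygen on C7a captures the cation. One operation therefore closes the five-membered ring and sets C2 trans to the existing C3 centre, irrespective of the carbinol configuration. The precursor is 4-bromo-2-[1,3-dihydroxy-1-(3,4,5-trimethoxyphenyl)propan-2-yl]phenol. Its C3 centre comes from an Evans aldol between an O-allyl arylacetyl imide and 3,4,5-trimethoxybenzaldehyde, followed by reductive auxiliary removal and deallylation. The C5 bromide then carries the side chain in by Heck coupling and DIBAL reduction.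

Key step: step 6

Remark on the chemistry: the primary hydroxyl is taken through the ring closure unprotected, on the assumption that only the C2 carbinol ionises under the chosen acid; the (R)-antipode of the auxiliary is the one that leads to (3S).

Step 1
Reactants: 1 2-(5-bromo-2-hydroxyphenyl)acetic acid
Product: 3 2-[5-bromo-2-(prop-2-en-1-yloxy)phenyl]acetic acid, via bis-allylated ester 2 (not isolated)
Conditions: allyl bromide (2.5 equiv), K2CO3, DMF, 50 °C; then 2 M NaOH, MeOH, rt; HCl to pH 2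
Reagents that add atoms: allyl bromide, C=CCBr; sodium hydroxide, [Na+].[OH-]
Why: Williamson O-alkylation allylates both the phenoxide and the carboxylate, and hydroxide then saponifies only the allyl ester because the aryl allyl ether offers no acyl group to attack; no stereocentre is involved.

Step 2
Reactants: 3 2-[5-bromo-2-(prop-2-en-1-yloxy)phenyl]acetic acid; 4 (4R)-4-benzyl-1,3-oxazolidin-2-one
Product: 6 (4R)-4-benzyl-3-{2-[5-bromo-2-(prop-2-en-1-yloxy)phenyl]acetyl}-1,3-oxazolidin-2-one, via mixed pivalic anhydride 5 (not isolated)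
Conditions: PivCl, Et3N, THF, −20 °C; then LiCl, 4, −20 °C → rt
Reagents that add atoms: pivaloyl chloride, CC(C)(C)C(Cl)=O (its acyl group is in 5 only, not in 6)
Why: N-acylation of the oxazolidinone through a mixed anhydride should work because the LiCl/Et3N-activated oxazolidinone attacks the unhindered arylacetyl carbonyl and not the tert-butyl-shielded pivaloyl one; the auxiliary centre is untouched.

Step 3
Reactants: 6 (4R)-4-benzyl-3-{2-[5-bromo-2-(prop-2-en-1-yloxy)phenyl]acetyl}-1,3-oxazolidin-2-one; 7 3,4,5-trimethoxybenzaldehyde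
Product: 10 (4R)-4-benzyl-3-[(2R,3R)-2-[5-bromo-2-(prop-2-en-1-yloxy)phenyl]-3-hydroxy-3-(3,4,5-trimethoxyphenyl)propanoyl]-1,3-oxazolidin-2-one, via Z-boron enolate 8 (not isolated), via boron aldolate 9 (not isolated)
Conditions: Bu2BOTf, i-Pr2NEt, CH2Cl2, −78 → 0 °C; 7, −78 → 0 °C; then pH 7 buffer, MeOH, 30% H2O2, 0 °C
Reagents that add atoms: dibutylboron triflate, CCCCB(CCCC)OS(=O)(=O)C(F)(F)F (its Bu2B group is in 8 and 9 only, not in 10)
Why: Evans syn aldol addition: soft enolisation gives the Z-boron enolate, which adds to the aldehyde through a Zimmerman–Traxler chair on the face left open by the benzyl group of the (R)-auxiliary, fixing the aryl-bearing carbon (the future C3) in the required sense and the carbinol as the syn (3R) epimer, whose configuration the later cation erases.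

Step 4
Reactants: 10 (4R)-4-benzyl-3-[(2R,3R)-2-[5-bromo-2-(prop-2-en-1-yloxy)phenyl]-3-hydroxy-3-(3,4,5-trimethoxyphenyl)propanoyl]-1,3-oxazolidin-2-one
Product: 11 (1R,2S)-2-[5-bromo-2-(prop-2-en-1-yloxy)phenyl]-1-(3,4,5-trimethoxyphenyl)propane-1,3-diol
Conditions: LiBH4, MeOH (1 equiv), THF, 0 °C
Reagents that add atoms: none
Why: Reductive cleavage of an N-acyloxazolidinone: borohydride attacks the more electrophilic exocyclic imide carbonyl and takes it to the primary alcohol at 0 °C, where the aryl bromide, the allyl ether and both stereocentres are left alone, and the auxiliary 4 is released for recovery.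

Step 5
Reactants: 11 (1R,2S)-2-[5-bromo-2-(prop-2-en-1-yloxy)phenyl]-1-(3,4,5-trimethoxyphenyl)propane-1,3-diol
Product: 12 4-bromo-2-[(1R,2S)-1,3-dihydroxy-1-(3,4,5-trimethoxyphenyl)propan-2-yl]phenol
Conditions: Pd(PPh3)4 (3 mol%), morpholine, THF, rt
Reagents that add atoms: none
Why: Tsuji–Trost deallylation: Pd(0) ionises the aryl allyl ether to a π-allyl complex that morpholine intercepts, under neutral conditions at room temperature where oxidative addition into the electron-rich aryl bromide is slow and the acid-labile benzylic carbinol is not ionised.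

Step 6
Reactants: 12 4-bromo-2-[(1R,2S)-1,3-dihydroxy-1-(3,4,5-trimethoxyphenyl)propan-2-yl]phenol
Product: 13 [(2R,3S)-5-bromo-2-(3,4,5-trimethoxyphenyl)-2,3-dihydro-1-benzofuran-3-yl]methanol
Conditions: TsOH·H2O (10 mol%), HFIP–CH2Cl2 (1:4), 0 °C → rt; NaHCO3 quench at full conversion
Reagents that add atoms: none
Why: Protonation of the C2 hydroxyl and loss of water give a benzylic cation delocalised into the 3,4,5-trimethoxyphenyl ring, and the ortho phenol oxygen adds to it to form O1–C2 (SN1 cyclodehydration). The closest known reaction type is the acid-catalysed cyclisation of 1-aryl-2-(2-hydroxyaryl)propane-1,3-diols to trans-2-aryl-3-(hydroxymethyl)-2,3-dihydrobenzofurans. The dihydrofuran ring closes in a 5-exo-trig mode, the oxygen adding to trigonal C2 while the C2=C(ipso) π bond of the quinoid resonance form stays outside the new ring. C2 is the only new stereocentre and is controlled by the existing C3 centre: the oxygen adds to the face of the planar cation away from the CH2OH group, and since the benzylic aryl ether can open again under the same acid, cis material should drain to the more stable trans (2R,3S) isomer, so the (1R) configuration from the aldol plays no part. The step needs chemoselectivity for the phenol over the primary hydroxyl, which is built in because only C2 can ionise and the primary oxygen could close only an oxetane, and it needs C3 to survive, which the fast intramolecular five-membered trapping, the non-basic fluoroalcohol medium and the low temperature should secure against proton loss from C3.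

Step 7
Reactants: 13 [(2R,3S)-5-bromo-2-(3,4,5-trimethoxyphenyl)-2,3-dihydro-1-benzofuran-3-yl]methanol; 14 methyl acrylate
Product: 15 methyl (2E)-3-[(2R,3S)-3-(hydroxymethyl)-2-(3,4,5-trimethoxyphenyl)-2,3-dihydro-1-benzofuran-5-yl]prop-2-enoate
Conditions: Pd(OAc)2 (5 mol%), P(o-tol)3 (10 mol%), Et3N, DMF, 100 °C
Reagents that add atoms: none
Why: Mizoroki–Heck reaction: oxidative addition into the C5–Br bond, syn carbopalladation of the acrylate and syn β-hydride elimination give the E-cinnamate, with the free alcohol and the two ring stereocentres as spectators under the amine base.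

Step 8
Reactants: 15 methyl (2E)-3-[(2R,3S)-3-(hydroxymethyl)-2-(3,4,5-trimethoxyphenyl)-2,3-dihydro-1-benzofuran-5-yl]prop-2-enoate
Product: 16 (2E)-3-[(2R,3S)-3-(hydroxymethyl)-2-(3,4,5-trimethoxyphenyl)-2,3-dihydro-1-benzofuran-5-yl]prop-2-en-1-ol
Conditions: DIBAL-H (4 equiv), CH2Cl2, −78 °C; Rochelle salt work-up
Reagents that add atoms: none
Why: DIBAL reduction of an α,β-unsaturated ester delivers hydride twice in the 1,2-sense to give the allylic alcohol with the E geometry retained, one extra equivalent being consumed by the free hydroxyl, and the non-acidic tartrate work-up protects the electron-rich cinnamyl alcohol and the benzylic ether at C2.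

Compound list
1 | 2-(5-bromo-2-hydroxyphenyl)acetic acid | OC(=O)Cc1cc(Br)ccc1O | starting material
2 | prop-2-en-1-yl 2-[5-bromo-2-(prop-2-en-1-yloxy)phenyl]acetate | C=CCOC(=O)Cc1cc(Br)ccc1OCC=C | intermediate (not isolated)
3 | 2-[5-bromo-2-(prop-2-en-1-yloxy)phenyl]acetic acid | OC(=O)Cc1cc(Br)ccc1OCC=C | intermediate
4 | (4R)-4-benzyl-1,3-oxazolidin-2-one | O=C1N[C@H](Cc2ccccc2)CO1 | starting material
5 | 2-[5-bromo-2-(prop-2-en-1-yloxy)phenyl]acetic pivalic anhydride | CC(C)(C)C(=O)OC(=O)Cc1cc(Br)ccc1OCC=C | intermediate (not isolated)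
6 | (4R)-4-benzyl-3-{2-[5-bromo-2-(prop-2-en-1-yloxy)phenyl]acetyl}-1,3-oxazolidin-2-one | O=C(Cc1cc(Br)ccc1OCC=C)N1[C@H](Cc2ccccc2)COC1=O | intermediate
7 | 3,4,5-trimethoxybenzaldehyde | COc1cc(C=O)cc(OC)c1OC | starting material
8 | (Z)-dibutylboron enolate of 6 | CCCCB(CCCC)O/C(=C\c1cc(Br)ccc1OCC=C)N1[C@H](Cc2ccccc2)COC1=O | intermediate (not isolated)
9 | O-dibutylboryl derivative (boron aldolate) of 10 | COc1cc([C@H](OB(CCCC)CCCC)[C@H](C(=O)N2[C@H](Cc3ccccc3)COC2=O)c4cc(Br)ccc4OCC=C)cc(OC)c1OC | intermediate (not isolated)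
10 | (4R)-4-benzyl-3-[(2R,3R)-2-[5-bromo-2-(prop-2-en-1-yloxy)phenyl]-3-hydroxy-3-(3,4,5-trimethoxyphenyl)propanoyl]-1,3-oxazolidin-2-one | COc1cc([C@H](O)[C@H](C(=O)N2[C@H](Cc3ccccc3)COC2=O)c4cc(Br)ccc4OCC=C)cc(OC)c1OC | intermediate
11 | (1R,2S)-2-[5-bromo-2-(prop-2-en-1-yloxy)phenyl]-1-(3,4,5-trimethoxyphenyl)propane-1,3-diol | COc1cc([C@H](O)[C@H](CO)c2cc(Br)ccc2OCC=C)cc(OC)c1OC | intermediate
12 | 4-bromo-2-[(1R,2S)-1,3-dihydroxy-1-(3,4,5-trimethoxyphenyl)propan-2-yl]phenol | COc1cc([C@H](O)[C@H](CO)c2cc(Br)ccc2O)cc(OC)c1OC | intermediate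
13 | [(2R,3S)-5-bromo-2-(3,4,5-trimethoxyphenyl)-2,3-dihydro-1-benzofuran-3-yl]methanol | COc1cc([C@@H]2Oc3ccc(Br)cc3[C@H]2CO)cc(OC)c1OC | intermediate
14 | methyl acrylate | C=CC(=O)OC | starting material
15 | methyl (2E)-3-[(2R,3S)-3-(hydroxymethyl)-2-(3,4,5-trimethoxyphenyl)-2,3-dihydro-1-benzofuran-5-yl]prop-2-enoate | COc1cc([C@@H]2Oc3ccc(/C=C/C(=O)OC)cc3[C@H]2CO)cc(OC)c1OC | intermediate
16 | (2E)-3-[(2R,3S)-3-(hydroxymethyl)-2-(3,4,5-trimethoxyphenyl)-2,3-dihydro-1-benzofuran-5-yl]prop-2-en-1-ol | COc1cc([C@@H]2Oc3ccc(/C=C/CO)cc3[C@H]2CO)cc(OC)c1OC | target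

Total step count: 8.
Longest linear sequence: 8 steps (1 → 16); the route is fully linear, with 4, 7 and 14 entering as purchased reagents.

Steps most likely to fail

Step 6 (key step). What may go wrong is diversion of the benzylic cation before it closes: fragmentation with loss of formaldehyde, capture by the primary hydroxyl of a second molecule, closure with too little facial bias, or proton loss from C3 that flattens the aldol-derived centre. The fallback changes the substrate and not the acid. It sets out from diol 11, whose primary hydroxyl is silylated selectively (TIPSCl, imidazole, DMF) to give (1R,2S)-2-[5-bromo-2-(prop-2-en-1-yloxy)phenyl]-3-[tri(propan-2-yl)silyloxy]-1-(3,4,5-trimethoxyphenyl)propan-1-ol F1. Deallylation as in step 5 gives 4-bromo-2-[(1R,2S)-1-hydroxy-3-[tri(propan-2-yl)silyloxy]-1-(3,4,5-trimethoxyphenyl)propan-2-yl]phenol F2. In F2 the cation has a single oxygen nucleophile, no free hydroxyl to fragment, and a bulky group on C3 to direct the closure. Acid closure then gives {[(2R,3S)-5-bromo-2-(3,4,5-trimethoxyphenyl)-2,3-dihydro-1-benzofuran-3-yl]methoxy}tri(propan-2-yl)silane F3, and TBAF in THF returns the route at 13.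

Step 3. What may go wrong is slow addition of the aryl-stabilised boron enolate to the electron-rich aldehyde, with retro-aldol cleavage of the aldolate on work-up, so that conversion drops and the α-centre epimerises. The fallback is a magnesium-catalysed direct anti-aldol under soft enolisation, made irreversible by silyl trapping. It sets out from acid 3, which is coupled as in step 2 (through 5) with (4S)-4-benzyl-1,3-oxazolidin-2-one to give (4S)-4-benzyl-3-{2-[5-bromo-2-(prop-2-en-1-yloxy)phenyl]acetyl}-1,3-oxazolidin-2-one F4. MgCl2 (cat.), Et3N and TMSCl in EtOAc at rt with aldehyde 7 should give the silylated anti adduct (4S)-4-benzyl-3-[(2R,3S)-2-[5-bromo-2-(prop-2-en-1-yloxy)phenyl]-3-(trimethylsilyloxy)-3-(3,4,5-trimethoxyphenyl)propanoyl]-1,3-oxazolidin-2-one F5. The enolate here is chelated by both imide carbonyls and is attacked on the face opposite to that used by the boron enolate, which is why the (S)-auxiliary is taken. Citric acid in MeOH frees the carbinol, (4S)-4-benzyl-3-[(2R,3S)-2-[5-bromo-2-(prop-2-en-1-yloxy)phenyl]-3-hydroxy-3-(3,4,5-trimethoxyphenyl)propanoyl]-1,3-oxazolidin-2-one F6. LiBH4 as in step 4 gives (1S,2S)-2-[5-bromo-2-(prop-2-en-1-yloxy)phenyl]-1-(3,4,5-trimethoxyphenyl)propane-1,3-diol F7, and deallylation as in step 5 gives 4-bromo-2-[(1S,2S)-1,3-dihydroxy-1-(3,4,5-trimethoxyphenyl)propan-2-yl]phenol F8. F8 is the carbinol epimer of 12 and ionises to the same cation, so the conditions of step 6 bring it back to the route at 13.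

Step 4. What may go wrong is retro-aldol fragmentation of the metal alkoxide formed under the hydride conditions, which competes with reduction because the aryl-stabilised imide enolate is a good leaving group, together with epimerisation next to the imide. The fallback masks the carbinol before the reduction. It sets out from 10, which is silylated (TESOTf, 2,6-lutidine, CH2Cl2, −78 °C) to (4R)-4-benzyl-3-[(2R,3R)-2-[5-bromo-2-(prop-2-en-1-yloxy)phenyl]-3-(triethylsilyloxy)-3-(3,4,5-trimethoxyphenyl)propanoyl]-1,3-oxazolidin-2-one F9. LiBH4 then gives (2S,3R)-2-[5-bromo-2-(prop-2-en-1-yloxy)phenyl]-3-(triethylsilyloxy)-3-(3,4,5-trimethoxyphenyl)propan-1-ol F10 without an alkoxide at the benzylic carbon, and TBAF in THF returns the route at 11.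

Further compounds
F1 | step 6 | (1R,2S)-2-[5-bromo-2-(prop-2-en-1-yloxy)phenyl]-3-[tri(propan-2-yl)silyloxy]-1-(3,4,5-trimethoxyphenyl)propan-1-ol | COc1cc([C@H](O)[C@H](CO[Si](C(C)C)(C(C)C)C(C)C)c2cc(Br)ccc2OCC=C)cc(OC)c1OC
F2 | step 6 | 4-bromo-2-[(1R,2S)-1-hydroxy-3-[tri(propan-2-yl)silyloxy]-1-(3,4,5-trimethoxyphenyl)propan-2-yl]phenol | COc1cc([C@H](O)[C@H](CO[Si](C(C)C)(C(C)C)C(C)C)c2cc(Br)ccc2O)cc(OC)c1OC
F3 | step 6 | {[(2R,3S)-5-bromo-2-(3,4,5-trimethoxyphenyl)-2,3-dihydro-1-benzofuran-3-yl]methoxy}tri(propan-2-yl)silane | COc1cc([C@@H]2Oc3ccc(Br)cc3[C@H]2CO[Si](C(C)C)(C(C)C)C(C)C)cc(OC)c1OC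
F4 | step 3 | (4S)-4-benzyl-3-{2-[5-bromo-2-(prop-2-en-1-yloxy)phenyl]acetyl}-1,3-oxazolidin-2-one | O=C(Cc1cc(Br)ccc1OCC=C)N1[C@@H](Cc2ccccc2)COC1=O
F5 | step 3 | (4S)-4-benzyl-3-[(2R,3S)-2-[5-bromo-2-(prop-2-en-1-yloxy)phenyl]-3-(trimethylsilyloxy)-3-(3,4,5-trimethoxyphenyl)propanoyl]-1,3-oxazolidin-2-one | COc1cc([C@@H](O[Si](C)(C)C)[C@H](C(=O)N2[C@@H](Cc3ccccc3)COC2=O)c4cc(Br)ccc4OCC=C)cc(OC)c1OC
F6 | step 3 | (4S)-4-benzyl-3-[(2R,3S)-2-[5-bromo-2-(prop-2-en-1-yloxy)phenyl]-3-hydroxy-3-(3,4,5-trimethoxyphenyl)propanoyl]-1,3-oxazolidin-2-one | COc1cc([C@@H](O)[C@H](C(=O)N2[C@@H](Cc3ccccc3)COC2=O)c4cc(Br)ccc4OCC=C)cc(OC)c1OC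
F7 | step 3 | (1S,2S)-2-[5-bromo-2-(prop-2-en-1-yloxy)phenyl]-1-(3,4,5-trimethoxyphenyl)propane-1,3-diol | COc1cc([C@@H](O)[C@H](CO)c2cc(Br)ccc2OCC=C)cc(OC)c1OC
F8 | step 3 | 4-bromo-2-[(1S,2S)-1,3-dihydroxy-1-(3,4,5-trimethoxyphenyl)propan-2-yl]phenol | COc1cc([C@@H](O)[C@H](CO)c2cc(Br)ccc2O)cc(OC)c1OC
F9 | step 4 | (4R)-4-benzyl-3-[(2R,3R)-2-[5-bromo-2-(prop-2-en-1-yloxy)phenyl]-3-(triethylsilyloxy)-3-(3,4,5-trimethoxyphenyl)propanoyl]-1,3-oxazolidin-2-one | COc1cc([C@H](O[Si](CC)(CC)CC)[C@H](C(=O)N2[C@H](Cc3ccccc3)COC2=O)c4cc(Br)ccc4OCC=C)cc(OC)c1OC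
F10 | step 4 | (2S,3R)-2-[5-bromo-2-(prop-2-en-1-yloxy)phenyl]-3-(triethylsilyloxy)-3-(3,4,5-trimethoxyphenyl)propan-1-ol | COc1cc([C@H](O[Si](CC)(CC)CC)[C@H](CO)c2cc(Br)ccc2OCC=C)cc(OC)c1OC
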